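**Retrosynthetic overview**
1. The target is an acyclic heptane chain, numbered here from C1 on the guaiacyl ring to C7 on the syringyl ring, with a syn-diacetate at C3 (R) and C5 (S). Both benzene rings are bought and no ring is formed at any stage.
2. Key disconnection C5–C6: nickel-catalysed stereoconvergent alkyl–alkyl coupling of the C5-epimeric 1-bromoalkyl acetate 16 with the homobenzylic zinc reagent 7. One operation joins the halves, sets C5 from both epimers and delivers C5 already as its acetate.
3. Enabling feature: C5 is a dialkyl carbinol carbon carrying an acetoxy group (O–C(=O)CH3) between the methylenes C4 and C6. At the aldehyde level plus acetyl bromide it becomes a centre whose radical is stabilised by the ester oxygen and whose ester carbonyl can bind nickel.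
4. 16 comes from (R)-β-acetoxy aldehyde 15, from ozonolysis of homoallylic acetate 13, from Brown allylation of aldehyde 10 (sets C3), from dihydroconiferyl alcohol 8. 7 comes from syringaldehyde 1 by benzylation, Wittig methylenation, hydroboration, Appel bromination and zinc insertion.
5. The last step is hydrogenolysis of the two aryl benzyl ethers.

Key step: step 12

Assumption: the sense of induction of the chiral nickel catalyst in step 12 is ligand-controlled; the ligand antipode that gives the 5S acetate is the one meant (to be assigned on a model aldehyde, both antipodes being accessible).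

**Route**

Step 1
Reactants: 1 4-hydroxy-3,5-dimethoxybenzaldehyde (syringaldehyde)
Product: 2 4-(benzyloxy)-3,5-dimethoxybenzaldehyde
Conditions: BnBr, K2CO3, DMF, 60 °C
Reagents that add atoms: benzyl bromide, BrCc1ccccc1
Why: Williamson ether synthesis (SN2 of the phenoxide on benzyl bromide); the aldehyde is inert to carbonate.

Step 2
Reactants: 2 4-(benzyloxy)-3,5-dimethoxybenzaldehyde
Product: 3 2-(benzyloxy)-5-ethenyl-1,3-dimethoxybenzene
Conditions: Ph3PCH3Br, KOtBu, THF, 0 °C to rt
Reagents that add atoms: methyltriphenylphosphonium bromide, C[P+](c1ccccc1)(c1ccccc1)c1ccccc1.[Br-]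
Why: Wittig methylenation with the non-stabilised ylide; a terminal alkene raises no geometry question.

Step 3
Reactants: 3 2-(benzyloxy)-5-ethenyl-1,3-dimethoxybenzene
Product: 5 2-[4-(benzyloxy)-3,5-dimethoxyphenyl]ethan-1-ol, via B-alkyl-9-BBN adduct 4 (not isolated)
Conditions: 9-BBN, THF, 0 °C to rt; then NaOH, H2O2, 0 °C to rt
Reagents that add atoms: hydrogen peroxide, OO (the alcohol oxygen); 9-BBN, B1C2CCCC1CCC2 (atoms only in intermediate 4)
Why: Hydroboration–oxidation; the bulky borane should place boron on the terminal carbon of the styrene, and alkaline peroxide replaces boron by OH.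

Step 4
Reactants: 5 2-[4-(benzyloxy)-3,5-dimethoxyphenyl]ethan-1-ol
Product: 6 2-(benzyloxy)-5-(2-bromoethyl)-1,3-dimethoxybenzene
Conditions: CBr4, PPh3, CH2Cl2, 0 °C
Reagents that add atoms: carbon tetrabromide, BrC(Br)(Br)Br
Why: Appel reaction; bromide displaces the oxyphosphonium group at a primary carbon by SN2.

Step 5
Reactants: 6 2-(benzyloxy)-5-(2-bromoethyl)-1,3-dimethoxybenzene
Product: 7 {2-[4-(benzyloxy)-3,5-dimethoxyphenyl]ethyl}zinc bromide (DMA solution, titrated and used as such)
Conditions: Zn dust (1.5 equiv), I2 (5 mol %), DMA, 70 °C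
Reagents that add atoms: zinc, [Zn]
Why: Direct oxidative insertion of iodine-activated zinc into a primary alkyl bromide in a polar aprotic solvent; aryl ethers are tolerated.

Step 6
Reactants: 8 3-(4-hydroxy-3-methoxyphenyl)propan-1-ol (dihydroconiferyl alcohol)
Product: 9 3-[4-(benzyloxy)-3-methoxyphenyl]propan-1-ol
Conditions: BnBr, K2CO3, acetone, reflux
Reagents that add atoms: benzyl bromide, BrCc1ccccc1
Why: Williamson etherification, chemoselective for the phenol because carbonate deprotonates it and not the primary alcohol.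

Step 7
Reactants: 9 3-[4-(benzyloxy)-3-methoxyphenyl]propan-1-ol
Product: 10 3-[4-(benzyloxy)-3-methoxyphenyl]propanal
Conditions: TEMPO (10 mol %), PhI(OAc)2, CH2Cl2, rt
Reagents that add atoms: none
Why: Oxoammonium (TEMPO/BAIB) oxidation of a primary alcohol stops at the aldehyde and leaves the protected arene alone.

Step 8
Reactants: 10 3-[4-(benzyloxy)-3-methoxyphenyl]propanal
Product: 12 (3R)-1-[4-(benzyloxy)-3-methoxyphenyl]hex-5-en-3-ol, via diisopinocampheylborinate 11 (not isolated)
Conditions: dIpc2B(allyl) (the reagent of the (+)-α-pinene series, salt-free), Et2O/pentane, −78 °C; then NaOH, H2O2, 0 °C to rt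
Reagents that add atoms: B-allyldiisopinocampheylborane of the (+)-α-pinene series, C=CCB([C@@H]1C[C@@H]2C[C@H]([C@H]1C)C2(C)C)[C@@H]1C[C@@H]2C[C@H]([C@H]1C)C2(C)C
Why: Brown allylboration through a closed chair transition state; the isopinocampheyl groups of this reagent should direct allyl to the Si face of the unbranched aldehyde, which sets C3 as R, and oxidative work-up frees the alcohol.

Step 9
Reactants: 12 (3R)-1-[4-(benzyloxy)-3-methoxyphenyl]hex-5-en-3-ol
Product: 13 (3R)-1-[4-(benzyloxy)-3-methoxyphenyl]hex-5-en-3-yl acetate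
Conditions: Ac2O, pyridine, DMAP (cat.), CH2Cl2, rt
Reagents that add atoms: acetic anhydride, CC(=O)OC(C)=O
Why: DMAP-catalysed acylation of a secondary alcohol; the C–O bond is not broken, so C3 keeps its configuration.

Step 10
Reactants: 13 (3R)-1-[4-(benzyloxy)-3-methoxyphenyl]hex-5-en-3-yl acetate
Product: 15 (3R)-5-[4-(benzyloxy)-3-methoxyphenyl]-1-oxopentan-3-yl acetate, via secondary ozonide 14 (not isolated)
Conditions: O3, CH2Cl2, −78 °C (Sudan Red end point); then PPh3, −78 °C to rt
Reagents that add atoms: ozone, [O-][O+]=O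
Why: Ozonolysis (cycloaddition, Criegee rearrangement, phosphine reduction) of the terminal alkene, which should react far faster than the arene; the neutral work-up protects the β-acetoxy aldehyde from elimination.

Step 11
Reactants: 15 (3R)-5-[4-(benzyloxy)-3-methoxyphenyl]-1-oxopentan-3-yl acetate
Product: 16 (3R)-5-[4-(benzyloxy)-3-methoxyphenyl]-1-bromopentane-1,3-diyl diacetate (both C1 epimers; C1 of this name is C5 of the target; used crude)
Conditions: AcBr (1.1 equiv), ZnBr2 (1 mol %), CH2Cl2, −20 to 0 °C; volatiles removed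
Reagents that add atoms: acetyl bromide, CC(Br)=O
Why: Lewis-acid-catalysed addition of an acyl bromide across the aldehyde C=O gives the 1-bromoalkyl ester; the new centre forms as both epimers, which does not matter because the next step is stereoconvergent.

Step 12
Reactants: 16 (3R)-5-[4-(benzyloxy)-3-methoxyphenyl]-1-bromopentane-1,3-diyl diacetate (epimer mixture); 7 {2-[4-(benzyloxy)-3,5-dimethoxyphenyl]ethyl}zinc bromide
Product: 17 (3R,5S)-1-[4-(benzyloxy)-3-methoxyphenyl]-7-[4-(benzyloxy)-3,5-dimethoxyphenyl]heptane-3,5-diyl diacetate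
Conditions: NiBr2·glyme (10 mol %), chiral bis(oxazoline) ligand (12 mol %), 7 (1.5 equiv, DMA solution), THF, 0 °C
Reagents that add atoms: none
Why: A chiral nickel(I) species abstracts bromine from either C5 epimer of 16 to give one planar C5 radical, which is captured by the ligand-bound nickel(II)–CH2CH2Ar complex formed by transmetalation from 7, and reductive elimination from nickel(III) forms the C5–C6 bond. The closest known reaction type is the nickel-catalysed enantioconvergent alkyl–alkyl Negishi coupling of racemic 1-haloalkyl esters (and other α-heteroatom-substituted secondary alkyl halides) with primary alkylzinc halides. No ring is closed. The new stereocentre C5 should be set as S by the chiral ligand on nickel (catalyst control), both epimers of 16 converging on it, while C3, which takes no part, stays R, so the 3,5-syn relationship follows. The step needs cross-coupling to outrun β-hydride elimination and reduction of the radical, and needs the catalyst to override any 1,3-bias from C3: the acetoxy oxygen on C5 stabilises the radical and its carbonyl oxygen gives nickel a second binding point, the C3 acetate sits γ to nickel and cannot β-eliminate, and esters and aryl benzyl ethers are inert to the alkylzinc halide at 0 °C.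

Step 13
Reactants: 17 (3R,5S)-1-[4-(benzyloxy)-3-methoxyphenyl]-7-[4-(benzyloxy)-3,5-dimethoxyphenyl]heptane-3,5-diyl diacetate
Product: 18 (3R,5S)-1-(4-hydroxy-3-methoxyphenyl)-7-(4-hydroxy-3,5-dimethoxyphenyl)heptane-3,5-diyl diacetate
Conditions: H2 (1 atm), 10 % Pd/C, EtOAc, rt
Reagents that add atoms: none
Why: Hydrogenolysis of aryl benzyl ethers over palladium under neutral conditions leaves the secondary acetates, both stereocentres and the arenes untouched.

**Compound list**
1 | 4-hydroxy-3,5-dimethoxybenzaldehyde (syringaldehyde) | COc1cc(C=O)cc(OC)c1O | starting material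
2 | 4-(benzyloxy)-3,5-dimethoxybenzaldehyde | COc1cc(C=O)cc(OC)c1OCc1ccccc1 | intermediate
3 | 2-(benzyloxy)-5-ethenyl-1,3-dimethoxybenzene | COc1cc(C=C)cc(OC)c1OCc1ccccc1 | intermediate
4 | 9-{2-[4-(benzyloxy)-3,5-dimethoxyphenyl]ethyl}-9-borabicyclo[3.3.1]nonane (not isolated) | COc1cc(CCB2C3CCCC2CCC3)cc(OC)c1OCc1ccccc1 | intermediate
5 | 2-[4-(benzyloxy)-3,5-dimethoxyphenyl]ethan-1-ol | COc1cc(CCO)cc(OC)c1OCc1ccccc1 | intermediate
6 | 2-(benzyloxy)-5-(2-bromoethyl)-1,3-dimethoxybenzene | COc1cc(CCBr)cc(OC)c1OCc1ccccc1 | intermediate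
7 | {2-[4-(benzyloxy)-3,5-dimethoxyphenyl]ethyl}zinc bromide | COc1cc(CC[Zn]Br)cc(OC)c1OCc1ccccc1 | intermediate
8 | 3-(4-hydroxy-3-methoxyphenyl)propan-1-ol (dihydroconiferyl alcohol) | COc1cc(CCCO)ccc1O | starting material
9 | 3-[4-(benzyloxy)-3-methoxyphenyl]propan-1-ol | COc1cc(CCCO)ccc1OCc1ccccc1 | intermediate
10 | 3-[4-(benzyloxy)-3-methoxyphenyl]propanal | COc1cc(CCC=O)ccc1OCc1ccccc1 | intermediate
11 | (3R)-1-[4-(benzyloxy)-3-methoxyphenyl]hex-5-en-3-yl diisopinocampheylborinate (not isolated) | COc1cc(CC[C@H](CC=C)OB([C@@H]2C[C@@H]3C[C@H]([C@H]2C)C3(C)C)[C@@H]2C[C@@H]3C[C@H]([C@H]2C)C3(C)C)ccc1OCc1ccccc1 | intermediate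
12 | (3R)-1-[4-(benzyloxy)-3-methoxyphenyl]hex-5-en-3-ol | COc1cc(CC[C@H](CC=C)O)ccc1OCc1ccccc1 | intermediate
13 | (3R)-1-[4-(benzyloxy)-3-methoxyphenyl]hex-5-en-3-yl acetate | COc1cc(CC[C@H](CC=C)OC(C)=O)ccc1OCc1ccccc1 | intermediate
14 | (2R)-4-[4-(benzyloxy)-3-methoxyphenyl]-1-(1,2,4-trioxolan-3-yl)butan-2-yl acetate (secondary ozonide, not isolated) | COc1cc(CC[C@H](CC2OCOO2)OC(C)=O)ccc1OCc1ccccc1 | intermediate
15 | (3R)-5-[4-(benzyloxy)-3-methoxyphenyl]-1-oxopentan-3-yl acetate | COc1cc(CC[C@H](CC=O)OC(C)=O)ccc1OCc1ccccc1 | intermediate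
16 | (3R)-5-[4-(benzyloxy)-3-methoxyphenyl]-1-bromopentane-1,3-diyl diacetate (both C1 epimers) | COc1cc(CC[C@H](CC(Br)OC(C)=O)OC(C)=O)ccc1OCc1ccccc1 | intermediate
17 | (3R,5S)-1-[4-(benzyloxy)-3-methoxyphenyl]-7-[4-(benzyloxy)-3,5-dimethoxyphenyl]heptane-3,5-diyl diacetate | COc1cc(CC[C@H](C[C@H](CCc2cc(OC)c(OCc3ccccc3)c(OC)c2)OC(C)=O)OC(C)=O)ccc1OCc1ccccc1 | intermediate
18 | (3R,5S)-1-(4-hydroxy-3-methoxyphenyl)-7-(4-hydroxy-3,5-dimethoxyphenyl)heptane-3,5-diyl diacetate | COc1cc(CC[C@H](C[C@H](CCc2cc(OC)c(O)c(OC)c2)OC(C)=O)OC(C)=O)ccc1O | target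

**Count**
Total steps: 13. Longest linear sequence: 8 steps (8 to 18, steps 6–13); the zinc reagent 7 is made in 5 steps from 1 and enters at step 12.

**Steps most likely to fail**

1. Step 12. The catalyst may fail to control C5 against the existing C3 centre, so the 3,5-anti isomer forms alongside, or the C5 radical may be diverted into reduction or enol acetate formation. The fallback builds the same C5–C6 bond by carbonyl addition and sets C5 by substrate control. It sets out from alcohol 12 and bromide 6 and comes back at 17. Alcohol 12 is silylated (TBSCl, imidazole, DMF) to tert-butyl{[(3R)-1-(4-benzyloxy-3-methoxyphenyl)hex-5-en-3-yl]oxy}dimethylsilane F1. Ozonolysis with phosphine work-up gives (3R)-5-[4-(benzyloxy)-3-methoxyphenyl]-3-[(tert-butyldimethylsilyl)oxy]pentanal F2. Bromide 6 is converted with magnesium in THF into {2-[4-(benzyloxy)-3,5-dimethoxyphenyl]ethyl}magnesium bromide F3, which is added to F2 at −78 °C to give the C5-epimeric (3R)-3-silyloxyheptan-5-ols F4. Dess–Martin oxidation gives the (3R)-3-silyloxyheptan-5-one F5, and HF·pyridine frees the (3R)-3-hydroxyheptan-5-one F6. Narasaka–Prasad reduction (Et2BOMe, NaBH4, THF/MeOH, −78 °C) should deliver hydride to the boron chelate from outside and give the syn (3R,5S)-heptane-3,5-diol F7. Acetylation (Ac2O, pyridine, DMAP) then gives 17.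

2. Step 11. The β-acetoxy aldehyde may lose acetic acid to the enal under the acidic conditions, acetyl bromide with the Lewis acid may cleave the aryl benzyl ethers, and the moisture-sensitive bromo acetate may hydrolyse before use. The fallback avoids the halo ester altogether; it sets out from aldehyde 15 and styrene 3 and comes back at 17. Hydroboration of 3 with Et2BH gives {2-[4-(benzyloxy)-3,5-dimethoxyphenyl]ethyl}diethylborane F8. Boron–zinc exchange with Et2Zn (volatiles removed) gives bis{2-[4-(benzyloxy)-3,5-dimethoxyphenyl]ethyl}zinc F9. F9 is added to 15 with Ti(OiPr)4 and catalytic (1R,2R)-1,2-bis(trifluoromethanesulfonamido)cyclohexane in toluene at −20 °C. Catalyst-controlled Si-face addition, as with simple aldehydes, should give (3R,5S)-1-[4-(benzyloxy)-3-methoxyphenyl]-7-[4-(benzyloxy)-3,5-dimethoxyphenyl]-5-hydroxyheptan-3-yl acetate F10. Acetylation gives 17.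

3. Step 10. Ozone may attack the electron-rich benzyloxy(methoxy)arene once the alkene is consumed, and the aldehyde may eliminate acetate during work-up or purification. The fallback takes ozone out of the route and cleaves the alkene through an isolated diol; it sets out from acetate 13 and comes back at 15. Catalytic osmium tetroxide with NMO in acetone/water gives (3R)-1-[4-(benzyloxy)-3-methoxyphenyl]-5,6-dihydroxyhexan-3-yl acetate F11 (both C5 epimers). Glycol cleavage with NaIO4 in buffered THF/water at 0 °C gives 15, used without chromatography.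

**Further compounds**
F1 | step 12 | tert-butyl{[(3R)-1-(4-benzyloxy-3-methoxyphenyl)hex-5-en-3-yl]oxy}dimethylsilane | COc1cc(CC[C@H](CC=C)O[Si](C)(C)C(C)(C)C)ccc1OCc1ccccc1
F2 | step 12 | (3R)-5-[4-(benzyloxy)-3-methoxyphenyl]-3-[(tert-butyldimethylsilyl)oxy]pentanal | COc1cc(CC[C@H](CC=O)O[Si](C)(C)C(C)(C)C)ccc1OCc1ccccc1
F3 | step 12 | {2-[4-(benzyloxy)-3,5-dimethoxyphenyl]ethyl}magnesium bromide | COc1cc(CC[Mg]Br)cc(OC)c1OCc1ccccc1
F4 | step 12 | (3R)-1-[4-(benzyloxy)-3-methoxyphenyl]-7-[4-(benzyloxy)-3,5-dimethoxyphenyl]-3-[(tert-butyldimethylsilyl)oxy]heptan-5-ol (both C5 epimers) | COc1cc(CC[C@H](CC(O)CCc2cc(OC)c(OCc3ccccc3)c(OC)c2)O[Si](C)(C)C(C)(C)C)ccc1OCc1ccccc1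
F5 | step 12 | (3R)-1-[4-(benzyloxy)-3-methoxyphenyl]-7-[4-(benzyloxy)-3,5-dimethoxyphenyl]-3-[(tert-butyldimethylsilyl)oxy]heptan-5-one | COc1cc(CC[C@H](CC(=O)CCc2cc(OC)c(OCc3ccccc3)c(OC)c2)O[Si](C)(C)C(C)(C)C)ccc1OCc1ccccc1
F6 | step 12 | (3R)-1-[4-(benzyloxy)-3-methoxyphenyl]-7-[4-(benzyloxy)-3,5-dimethoxyphenyl]-3-hydroxyheptan-5-one | COc1cc(CC[C@H](CC(=O)CCc2cc(OC)c(OCc3ccccc3)c(OC)c2)O)ccc1OCc1ccccc1
F7 | step 12 | (3R,5S)-1-[4-(benzyloxy)-3-methoxyphenyl]-7-[4-(benzyloxy)-3,5-dimethoxyphenyl]heptane-3,5-diol | COc1cc(CC[C@H](C[C@H](CCc2cc(OC)c(OCc3ccccc3)c(OC)c2)O)O)ccc1OCc1ccccc1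
F8 | step 11 | {2-[4-(benzyloxy)-3,5-dimethoxyphenyl]ethyl}diethylborane | COc1cc(CCB(CC)CC)cc(OC)c1OCc1ccccc1
F9 | step 11 | bis{2-[4-(benzyloxy)-3,5-dimethoxyphenyl]ethyl}zinc | COc1cc(CC[Zn]CCc2cc(OC)c(OCc3ccccc3)c(OC)c2)cc(OC)c1OCc1ccccc1
F10 | step 11 | (3R,5S)-1-[4-(benzyloxy)-3-methoxyphenyl]-7-[4-(benzyloxy)-3,5-dimethoxyphenyl]-5-hydroxyheptan-3-yl acetate | COc1cc(CC[C@H](C[C@H](CCc2cc(OC)c(OCc3ccccc3)c(OC)c2)O)OC(C)=O)ccc1OCc1ccccc1
F11 | step 10 | (3R)-1-[4-(benzyloxy)-3-methoxyphenyl]-5,6-dihydroxyhexan-3-yl acetate (both C5 epimers) | COc1cc(CC[C@H](CC(O)CO)OC(C)=O)ccc1OCc1ccccc1
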